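**Plan**

- Artelasticin is 5,7,2',4'-tetrahydroxy-3,6,8-triprenylflavone. It has no stereocentre, and each alkene carries two methyl groups, so there is nothing stereochemical to control.
- Retrosynthesis: the four phenols are masked as methoxymethyl (MOM) ethers, then ring C is cut at C3-C4 and at O1-C2.
- Enabling feature: the C4 carbonyl sits on ring A ortho to O1, so ring A plus C4 is a salicylaldehyde (formyl carbon = C4, phenol oxygen = O1). C2=C3, carrying ring B and the 3-prenyl chain, is an internal aryl prenyl alkyne.
- Further cuts: the C6 and C8 prenyl bonds lead back to 2,4,6-trihydroxybenzaldehyde and prenyl bromide. The alkyne leads back to 2,4-dihydroxybenzaldehyde (one-carbon homologation) and prenyl bromide (propargylic C-C bond).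
- Forward: rings A and B are bought. Ring A is bis-prenylated and protected; ring B is turned into the prenyl alkyne. Ring C is closed in the rhodium-catalysed formyl C-H/alkyne annulation, and global deprotection ends the route.

Key step: step 6

Remark: in the last step the O5 ether next to the carbonyl is taken to fall first; the later partly deprotected flavones are mixtures of positional isomers and are not numbered. Bought reagents (MOMCl, bases, the Ohira-Bestmann reagent, EtMgBr) carry no numbers.

**Step 1**
Reactants: 1 2,4,6-trihydroxybenzaldehyde; 2 prenyl bromide (1-bromo-3-methylbut-2-ene)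
Product: 4 2,4,6-trihydroxy-3,5-bis(3-methylbut-2-enyl)benzaldehyde, via mono-C-prenyl aldehyde 3 (not isolated)
Conditions: 2 (2.1 equiv), 10% aq. KOH, 0 °C to rt, N2; then cold 1 M HCl to pH 4
Reagents that add atoms: none
Why: Phenoxide C-alkylation of the phloroglucinol nucleus in water, where the solvated oxygens are shielded and the two free ring positions C3 and C5 take the prenyl groups, is the reaction type by which acylphloroglucinols are bis-prenylated to deoxyhumulones, and limiting 2 to two equivalents should hold back geminal over-alkylation.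

**Step 2**
Reactants: 4 2,4,6-trihydroxy-3,5-bis(3-methylbut-2-enyl)benzaldehyde
Product: 6 2-hydroxy-4,6-bis(methoxymethoxy)-3,5-bis(3-methylbut-2-enyl)benzaldehyde, via 4-O-MOM ether 5 (not isolated)
Conditions: MOMCl (2.3 equiv), i-Pr2NEt (3 equiv), CH2Cl2, 0 °C to rt
Reagents that add atoms: chloromethyl methyl ether (MOMCl), COCCl
Why: Williamson-type O-alkylation with an amine base should protect the two hydroxyls that are not locked in the hydrogen bond to the formyl group and leave the chelated 2-hydroxyl free as the handle for rhodium, as in the standard bis-protection of 2,4,6-trihydroxyaryl carbonyl compounds.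

**Step 3**
Reactants: 7 2,4-dihydroxybenzaldehyde
Product: 9 2,4-bis(methoxymethoxy)benzaldehyde, via 4-O-MOM aldehyde 8 (not isolated)
Conditions: NaH (2.4 equiv), DMF, 0 °C; MOMCl (2.4 equiv), 0 °C to rt
Reagents that add atoms: chloromethyl methyl ether (MOMCl), COCCl
Why: Williamson ether synthesis on the bis-phenoxide, with NaH chosen so that the chelated 2-hydroxyl is alkylated as well as the 4-hydroxyl.

**Step 4**
Reactants: 9 2,4-bis(methoxymethoxy)benzaldehyde
Product: 11 1-ethynyl-2,4-bis(methoxymethoxy)benzene, via diazoalkene 10 (not isolated)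
Conditions: dimethyl (1-diazo-2-oxopropyl)phosphonate (1.3 equiv), K2CO3 (2 equiv), MeOH, 0 °C to rt
Reagents that add atoms: dimethyl (1-diazo-2-oxopropyl)phosphonate (Ohira-Bestmann reagent), COP(=O)(OC)C(=[N+]=[N-])C(C)=O
Why: Seyferth-Gilbert homologation in the Ohira-Bestmann form, in which methanolysis of the reagent gives the dimethyl (diazomethyl)phosphonate anion, Horner-Wadsworth-Emmons olefination gives the diazoalkene, and loss of N2 with a 1,2-hydrogen shift gives the terminal alkyne under mildly basic conditions that MOM ethers tolerate.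

**Step 5**
Reactants: 11 1-ethynyl-2,4-bis(methoxymethoxy)benzene; 2 prenyl bromide
Product: 13 2,4-bis(methoxymethoxy)-1-(5-methylhex-4-en-1-ynyl)benzene, via alkynylmagnesium bromide 12 (not isolated)
Conditions: EtMgBr (1.05 equiv), THF, 0 to 40 °C; then CuCl (5 mol%), 2 (1.2 equiv), THF, rt to 50 °C
Reagents that add atoms: none
Why: Deprotonation of the terminal alkyne and copper-catalysed coupling of the alkynyl Grignard reagent with a primary allylic bromide is the standard entry to 1,4-enynes, and attack at the unsubstituted terminus of the prenyl unit is expected because the SN2' path would create a quaternary carbon.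

**Step 6**
Reactants: 6 2-hydroxy-4,6-bis(methoxymethoxy)-3,5-bis(3-methylbut-2-enyl)benzaldehyde; 13 2,4-bis(methoxymethoxy)-1-(5-methylhex-4-en-1-ynyl)benzene
Product: 14 5,7-bis(methoxymethoxy)-2-[2,4-bis(methoxymethoxy)phenyl]-3,6,8-tris(3-methylbut-2-enyl)-4H-chromen-4-one (5,7,2',4'-tetrakis-O-MOM artelasticin)
Conditions: [Cp*RhCl2]2 (Cp* = C5Me5, 2.5 mol%), Cu(OAc)2·H2O (2.2 equiv), 13 (1.2 equiv), o-xylene, 120 °C, N2
Reagents that add atoms: none
Why: Acetate-assisted binding of the chelated phenol to trivalent rhodium brings the formyl C-H to the metal and its cleavage gives a five-membered acyl rhodacycle; the alkyne then inserts into the rhodium-acyl bond (new C3-C4 bond) to give a seven-membered oxa-rhodacycle, C-O reductive elimination forms O1-C2, and Cu(OAc)2 returns the monovalent rhodium to the trivalent state. The closest known reaction is the rhodium-catalysed oxidative coupling of salicylaldehydes with internal alkynes to 2,3-disubstituted chromones, applied here to a more highly substituted pair. Ring C is closed as a formal [4+2] annulation, the six-membered pyranone arising by contraction of the seven-membered rhodacycle in the C-O reductive elimination. No stereocentre is formed. The step needs one orientation of insertion: the aryl-bearing alkyne carbon should take the position on rhodium, favoured by conjugation and by possible chelation of the 2'-methoxymethoxy oxygen, which places ring B at C2 and the prenyl chain at C3. Chemoselectivity rests on the single free hydroxyl of 6, on ring A carrying no aromatic C-H, and on the trisubstituted alkenes being far poorer insertion partners than the alkyne.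

**Step 7**
Reactants: 14 5,7,2',4'-tetrakis-O-MOM artelasticin
Product: 16 artelasticin [5,7-dihydroxy-2-(2,4-dihydroxyphenyl)-3,6,8-tris(3-methylbut-2-enyl)-4H-chromen-4-one], via 5-hydroxy tris-MOM flavone 15 (not isolated)
Conditions: 3 M aq. HCl, MeOH, 50 °C, stopped at full conversion
Reagents that add atoms: none
Why: Acid-catalysed acetal exchange with methanol (methanolysis of phenolic MOM ethers) should release the four hydroxyls, the carbonyl-flanked O5 ether first, and the moderate acid strength and temperature are chosen so that the trisubstituted alkenes are not protonated, as in many prenylflavonoid end games.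

**Compound list**

1 | 2,4,6-trihydroxybenzaldehyde | O=Cc1c(O)cc(O)cc1O | starting material
2 | prenyl bromide (1-bromo-3-methylbut-2-ene) | CC(C)=CCBr | starting material
3 | 2,4,6-trihydroxy-3-(3-methylbut-2-enyl)benzaldehyde (not isolated) | O=Cc1c(O)cc(O)c(CC=C(C)C)c1O | intermediate
4 | 2,4,6-trihydroxy-3,5-bis(3-methylbut-2-enyl)benzaldehyde | O=Cc1c(O)c(CC=C(C)C)c(O)c(CC=C(C)C)c1O | intermediate
5 | 2,6-dihydroxy-4-(methoxymethoxy)-3,5-bis(3-methylbut-2-enyl)benzaldehyde (not isolated) | O=Cc1c(O)c(CC=C(C)C)c(OCOC)c(CC=C(C)C)c1O | intermediate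
6 | 2-hydroxy-4,6-bis(methoxymethoxy)-3,5-bis(3-methylbut-2-enyl)benzaldehyde | O=Cc1c(O)c(CC=C(C)C)c(OCOC)c(CC=C(C)C)c1OCOC | intermediate
7 | 2,4-dihydroxybenzaldehyde | O=Cc1ccc(O)cc1O | starting material
8 | 2-hydroxy-4-(methoxymethoxy)benzaldehyde (not isolated) | O=Cc1ccc(OCOC)cc1O | intermediate
9 | 2,4-bis(methoxymethoxy)benzaldehyde | O=Cc1ccc(OCOC)cc1OCOC | intermediate
10 | 1-(2-diazoethenyl)-2,4-bis(methoxymethoxy)benzene (not isolated) | [N-]=[N+]=C=Cc1ccc(OCOC)cc1OCOC | intermediate
11 | 1-ethynyl-2,4-bis(methoxymethoxy)benzene | C#Cc1ccc(OCOC)cc1OCOC | intermediate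
12 | {[2,4-bis(methoxymethoxy)phenyl]ethynyl}magnesium bromide (not isolated) | Br[Mg]C#Cc1ccc(OCOC)cc1OCOC | intermediate
13 | 2,4-bis(methoxymethoxy)-1-(5-methylhex-4-en-1-ynyl)benzene | CC(C)=CCC#Cc1ccc(OCOC)cc1OCOC | intermediate
14 | 5,7-bis(methoxymethoxy)-2-[2,4-bis(methoxymethoxy)phenyl]-3,6,8-tris(3-methylbut-2-enyl)-4H-chromen-4-one | CC(C)=CCc1c(OCOC)c(CC=C(C)C)c2oc(-c3ccc(OCOC)cc3OCOC)c(CC=C(C)C)c(=O)c2c1OCOC | intermediate
15 | 5-hydroxy-7-(methoxymethoxy)-2-[2,4-bis(methoxymethoxy)phenyl]-3,6,8-tris(3-methylbut-2-enyl)-4H-chromen-4-one (not isolated) | CC(C)=CCc1c(OCOC)c(CC=C(C)C)c2oc(-c3ccc(OCOC)cc3OCOC)c(CC=C(C)C)c(=O)c2c1O | intermediate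
16 | artelasticin, 5,7-dihydroxy-2-(2,4-dihydroxyphenyl)-3,6,8-tris(3-methylbut-2-enyl)-4H-chromen-4-one | CC(C)=CCc1c(O)c(CC=C(C)C)c2oc(-c3ccc(O)cc3O)c(CC=C(C)C)c(=O)c2c1O | target

**Totals**

Total step count: 7. Longest linear sequence: 5 steps (steps 3, 4, 5, 6 and 7, from 2,4-dihydroxybenzaldehyde 7).

**Steps most likely to fail**

Step 6 (annulation). The alkyne may insert in the wrong orientation, the acyl rhodium species may lose CO, the skipped enyne may isomerise to an allene under the hot acetate conditions, or the ortho-prenyl phenol may be attacked oxidatively. The fallback builds ring C stepwise; it sets out from aldehyde 6, terminal alkyne 11 and prenyl bromide 2 and returns at 14. The lithium acetylide of 11 (n-BuLi, THF, -78 °C, in excess because the phenol consumes one equivalent) adds to the formyl group of 6 to give the racemic propargylic alcohol F1. MnO2 in CH2Cl2 oxidises it to the 2-hydroxyaryl ynone F2, which removes the stereocentre. Amine-mediated 6-endo-dig oxa-Michael cyclisation (Et2NH, EtOH) gives the 3-unsubstituted flavone F3. C3 is then lithiated with LDA (THF, -78 °C) and the 3-lithioflavone is alkylated with 2, which gives 14.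

Step 1 (bis-C-prenylation). Throughput may be lost to under-alkylation, geminal over-alkylation with dearomatisation, O-alkylation and air oxidation of the electron-rich product. The fallback uses directed metalation; it sets out from prenyl bromide 2 and commercial phloroglucinol and returns at aldehyde 6, so that steps 1 and 2 are both replaced. Phloroglucinol is converted with NaH and MOMCl into 1,3,5-tris(methoxymethoxy)benzene F4. Lithiation between two MOM ethers (n-BuLi, THF, 0 °C) and alkylation with 2 gives the mono-prenyl arene F5. A second lithiation and alkylation gives the diprenyl arene F6. A third lithiation at the last free ring position and a DMF quench gives the tris-MOM aldehyde F7. Brief exposure to dilute HCl in MeOH at rt should remove one of the two equivalent MOM ethers flanking the formyl group, the freed hydroxyl then chelating the carbonyl, and give 6.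

Step 7 (global deprotection). Protonation of a prenyl alkene and capture of the cation by a neighbouring freed hydroxyl would close 2,2-dimethylchroman rings. The fallback avoids Brønsted acid; it sets out from 14 and returns at 16. TMSOTf with 2,2'-bipyridyl in CH2Cl2 at 0 °C exchanges the aromatic MOM ethers for silyl ethers under buffered conditions and gives the tetrakis(trimethylsilyl) ether F8, which water hydrolyses to 16 at work-up.

**Further compounds**

F1 | step 6 | 2-{1-hydroxy-3-[2,4-bis(methoxymethoxy)phenyl]prop-2-yn-1-yl}-3,5-bis(methoxymethoxy)-4,6-bis(3-methylbut-2-enyl)phenol (racemic) | OC(C#Cc1ccc(OCOC)cc1OCOC)c1c(O)c(CC=C(C)C)c(OCOC)c(CC=C(C)C)c1OCOC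
F2 | step 6 | 1-[2-hydroxy-4,6-bis(methoxymethoxy)-3,5-bis(3-methylbut-2-enyl)phenyl]-3-[2,4-bis(methoxymethoxy)phenyl]prop-2-yn-1-one | O=C(C#Cc1ccc(OCOC)cc1OCOC)c1c(O)c(CC=C(C)C)c(OCOC)c(CC=C(C)C)c1OCOC
F3 | step 6 | 5,7-bis(methoxymethoxy)-2-[2,4-bis(methoxymethoxy)phenyl]-6,8-bis(3-methylbut-2-enyl)-4H-chromen-4-one | CC(C)=CCc1c(OCOC)c(CC=C(C)C)c2oc(-c3ccc(OCOC)cc3OCOC)cc(=O)c2c1OCOC
F4 | step 1 | 1,3,5-tris(methoxymethoxy)benzene | COCOc1cc(OCOC)cc(OCOC)c1
F5 | step 1 | 1,3,5-tris(methoxymethoxy)-2-(3-methylbut-2-enyl)benzene | COCOc1cc(OCOC)c(CC=C(C)C)c(OCOC)c1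
F6 | step 1 | 1,3,5-tris(methoxymethoxy)-2,4-bis(3-methylbut-2-enyl)benzene | COCOc1cc(OCOC)c(CC=C(C)C)c(OCOC)c1CC=C(C)C
F7 | step 1 | 2,4,6-tris(methoxymethoxy)-3,5-bis(3-methylbut-2-enyl)benzaldehyde | O=Cc1c(OCOC)c(CC=C(C)C)c(OCOC)c(CC=C(C)C)c1OCOC
F8 | step 7 | 5,7-bis(trimethylsilyloxy)-2-[2,4-bis(trimethylsilyloxy)phenyl]-3,6,8-tris(3-methylbut-2-enyl)-4H-chromen-4-one | CC(C)=CCc1c(O[Si](C)(C)C)c(CC=C(C)C)c2oc(-c3ccc(O[Si](C)(C)C)cc3O[Si](C)(C)C)c(CC=C(C)C)c(=O)c2c1O[Si](C)(C)C
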